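**Strategy.** The enone is cut between the ketone carbon on C8 of ring A (the benzene ring of the chroman) and its neighbouring alkene carbon. A Liebeskind–Srogl acyl cross-coupling joins the S-phenyl thioester of the (3R)-chromanol acid to (E)-2-(4-hydroxyphenyl)vinylboronic acid. It exploits the C8–C(=O)–CH=CH–ring B array as an aroyl electrophile plus an alkenyl nucleophile: in one base-free operation the ketone–alkene bond forms, the preformed E alkene is transferred with retention, and the target emerges with the C3 alcohol and the phenol unprotected. The C3 stereocentre comes earlier from Jacobsen epoxidation of a 2,2-dimethyl-2H-chromene, built by a propargyl ether Claisen cascade, followed by benzylic hydrogenolysis.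

Key step: step 7

Remark: chroman numbering is O1, C2 (gem-dimethyl), C3 (carbinol), C4, C4a, C5 (OMe), C8 (acyl), C8a. "salen" denotes N,N'-bis(3,5-di-tert-butylsalicylidene)-(1R,2R)-cyclohexane-1,2-diaminate; its chloride complex of trivalent manganese, (R,R)-(salen)MnCl, is assumed to give the (3R,4R)-epoxide, as it does with simple 2,2-dimethyl-2H-chromenes. The target's C3 centre is R.

Step 1
Reactants: 1 methyl 2-hydroxy-4-methoxybenzoate; 2 3-chloro-3-methylbut-1-yne
Product: 3 methyl 4-methoxy-2-[(2-methylbut-3-yn-2-yl)oxy]benzoate
Conditions: DBU, CuCl2·2H2O (cat.), MeCN, 0 °C to rt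
Reagents that add atoms: none
Why: Copper-catalysed propargylic etherification, in which the copper acetylide of 2 ionises to a copper allenylidene that the phenoxide attacks at the tertiary carbon, avoiding an SN2 reaction on a tertiary halide.

Step 2
Reactants: 3 methyl 4-methoxy-2-[(2-methylbut-3-yn-2-yl)oxy]benzoate
Product: 6 methyl 5-methoxy-2,2-dimethyl-2H-chromene-8-carboxylate, via ortho-allenylphenol 4 (not isolated), via ortho-quinone methide 5 (not isolated)
Conditions: N,N-diethylaniline, 180 °C
Reagents that add atoms: none
Why: Aryl propargyl ether Claisen rearrangement to the only free ortho carbon (between the ether oxygen and the methoxy group), enolisation to 4, 1,5-hydrogen shift to 5 and oxa-6π electrocyclisation should give the chromene with the ester at C8 and the methoxy group at C5; no stereocentre is formed.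

Step 3
Reactants: 6 methyl 5-methoxy-2,2-dimethyl-2H-chromene-8-carboxylate
Product: 7 methyl (3R,4R)-3,4-epoxy-5-methoxy-2,2-dimethylchromane-8-carboxylate
Conditions: (R,R)-(salen)MnCl (4 mol %), aq. NaOCl (pH 11.3), 4-phenylpyridine N-oxide (20 mol %), CH2Cl2, 0 °C
Reagents that add atoms: sodium hypochlorite, [Na+].[O-]Cl
Why: Jacobsen epoxidation, for which cis-configured 2,2-dimethyl-2H-chromenes are a privileged substrate class; the chiral oxo-manganese species should deliver oxygen to one face of C3=C4 and so set C3 as R (catalyst control), and the acid-labile epoxide is filtered through basic alumina and used at once.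

Step 4
Reactants: 7 methyl (3R,4R)-3,4-epoxy-5-methoxy-2,2-dimethylchromane-8-carboxylate
Product: 8 methyl (3R)-3-hydroxy-5-methoxy-2,2-dimethylchromane-8-carboxylate
Conditions: H2 (1 atm), Pd/C, EtOAc, rt
Reagents that add atoms: none
Why: Catalytic hydrogenolysis of an aryl epoxide cleaves only the benzylic C4–O bond, so C4 becomes CH2 while the C3–O bond and its R configuration stay untouched; the ester and aryl ethers are inert.

Step 5
Reactants: 8 methyl (3R)-3-hydroxy-5-methoxy-2,2-dimethylchromane-8-carboxylate
Product: 9 S-phenyl (3R)-3-hydroxy-5-methoxy-2,2-dimethylchromane-8-carbothioate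
Conditions: AlMe3 (3 equiv.), PhSH (3 equiv.), CH2Cl2, 0 °C to 40 °C; aqueous Rochelle salt work-up
Reagents that add atoms: thiophenol, Sc1ccccc1
Why: Ester-to-thioester exchange with the aluminium thiolate Me2AlSPh formed in the flask, driven by the strong Al–OMe bond; the C3 alcohol is only masked as its aluminium alkoxide until work-up.

Step 6
Reactants: 10 4-ethynylphenol
Product: 12 (E)-2-(4-hydroxyphenyl)vinylboronic acid, via bis(catecholboryl) adduct 11 (not isolated)
Conditions: catecholborane (2.2 equiv.), THF, 0 °C to 70 °C; then H2O, rt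
Reagents that add atoms: catecholborane, B1Oc2ccccc2O1; water, O
Why: The first equivalent of catecholborane masks the phenol as an aryl borate, the second adds syn and anti-Markovnikov across the terminal alkyne (Brown hydroboration) to fix the E geometry, and water then hydrolyses both boron esters.

Step 7
Reactants: 9 S-phenyl (3R)-3-hydroxy-5-methoxy-2,2-dimethylchromane-8-carbothioate; 12 (E)-2-(4-hydroxyphenyl)vinylboronic acid
Product: 13 (E)-1-[(3R)-3-hydroxy-5-methoxy-2,2-dimethylchroman-8-yl]-3-(4-hydroxyphenyl)prop-2-en-1-one (target)
Conditions: Pd2(dba)3 (2.5 mol %), tri(2-furyl)phosphine (15 mol %), CuTC (copper thiophene-2-carboxylate, CuO2CC4H3S; 1.6 equiv.), THF, 50 °C, argon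
Reagents that add atoms: none
Why: Liebeskind–Srogl acyl cross-coupling: zerovalent palladium inserts into the C(acyl)–S bond of 9, the copper carboxylate binds the thiolate sulfur while its carboxylate activates boron, the E-alkenyl group is transferred to the acyl-palladium species with retention, and reductive elimination forms the ketone–alkene bond. The closest known reaction type is the palladium-catalysed, copper-carboxylate-mediated coupling of thiol esters with aryl- and alkenylboronic acids to give ketones and enones. No ring is closed and no stereocentre is created; the E geometry is the one fixed by syn-hydroboration in step 6, and the C3 carbinol is remote and not epimerisable. The step needs chemoselectivity for the thioester over the free alcohol and phenol, which the base-free neutral medium should secure because neither O–H group is activated, and it needs acyl retention over decarbonylation, which the electron-rich aroyl group and the mild temperature favour. Capture of the thiolate as its copper salt should also keep it from adding to the enone that is formed.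

**Compound list**

1 | methyl 2-hydroxy-4-methoxybenzoate | COc1ccc(C(=O)OC)c(O)c1 | starting material
2 | 3-chloro-3-methylbut-1-yne | CC(C)(Cl)C#C | starting material
3 | methyl 4-methoxy-2-[(2-methylbut-3-yn-2-yl)oxy]benzoate | COc1ccc(C(=O)OC)c(OC(C)(C)C#C)c1 | intermediate
4 | methyl 2-hydroxy-4-methoxy-3-(3-methylbuta-1,2-dien-1-yl)benzoate (ortho-allenylphenol) | COc1ccc(C(=O)OC)c(O)c1C=C=C(C)C | intermediate
5 | methyl 4-methoxy-5-(3-methylbut-2-en-1-ylidene)-6-oxocyclohexa-1,3-diene-1-carboxylate (ortho-quinone methide) | COC1=CC=C(C(=O)OC)C(=O)C1=CC=C(C)C | intermediate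
6 | methyl 5-methoxy-2,2-dimethyl-2H-chromene-8-carboxylate | COc1ccc(C(=O)OC)c2c1C=CC(C)(C)O2 | intermediate
7 | methyl (3R,4R)-3,4-epoxy-5-methoxy-2,2-dimethylchromane-8-carboxylate | COc1ccc(C(=O)OC)c2c1[C@H]3O[C@H]3C(C)(C)O2 | intermediate
8 | methyl (3R)-3-hydroxy-5-methoxy-2,2-dimethylchromane-8-carboxylate | COc1ccc(C(=O)OC)c2c1C[C@@H](O)C(C)(C)O2 | intermediate
9 | S-phenyl (3R)-3-hydroxy-5-methoxy-2,2-dimethylchromane-8-carbothioate | COc1ccc(C(=O)Sc3ccccc3)c2c1C[C@@H](O)C(C)(C)O2 | intermediate
10 | 4-ethynylphenol | Oc1ccc(C#C)cc1 | starting material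
11 | 2-{(E)-2-[4-(1,3,2-benzodioxaborol-2-yloxy)phenyl]vinyl}-1,3,2-benzodioxaborole (bis(catecholboryl) adduct) | c1ccc2OB(Oc3ccc(/C=C/B4Oc5ccccc5O4)cc3)Oc2c1 | intermediate
12 | (E)-2-(4-hydroxyphenyl)vinylboronic acid | OB(O)/C=C/c1ccc(O)cc1 | intermediate
13 | (E)-1-[(3R)-3-hydroxy-5-methoxy-2,2-dimethylchroman-8-yl]-3-(4-hydroxyphenyl)prop-2-en-1-one | COc1ccc(C(=O)/C=C/c2ccc(O)cc2)c2c1C[C@@H](O)C(C)(C)O2 | target

**Step count.** Total: 7 steps. Longest linear sequence: 6 steps (steps 1–5 and 7).

**Steps most likely to fail and fallbacks**

Step 7. The boron-to-palladium transfer may be slow, the electron-rich alkenylboronic acid may protodeboronate, or the acyl-palladium species may decarbonylate. The fallback forms the same bond by carbonyl addition instead of cross-coupling; it sets out from 8 and 10 and returns at 13. Ester 8 is treated with MeNH(OMe)·HCl and i-PrMgCl (THF, −20 °C) to give the N-methoxy-N-methylamide F1. Alkyne 10 is silylated (TBSCl, imidazole, DMF) to tert-butyl(4-ethynylphenoxy)dimethylsilane F2. F2 is hydrozirconated with Cp2Zr(H)Cl and iodinated (I2, THF) to the (E)-alkenyl iodide F3. Iodine–lithium exchange (t-BuLi, 2 equiv., Et2O, −78 °C) should give the (E)-alkenyllithium F4 with retention. F4 adds to the magnesium alkoxide of F1; the chelated tetrahedral intermediate should collapse on work-up to the silyl-protected chalcone F5. TBAF buffered with AcOH (THF, 0 °C) then returns 13.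

Step 4. Isomerisation of the electron-rich epoxide to the ketone, or its solvolysis, may outrun hydrogenolysis. The fallback makes the isomerisation deliberate; it sets out from 7 and returns at 8. Catalytic BF3·OEt2 in CH2Cl2 at −78 °C (Meinwald rearrangement, 1,2-hydride shift to the benzylic cation) should convert 7 into methyl 5-methoxy-2,2-dimethyl-3-oxochromane-8-carboxylate F6. A CBS reduction ((S)-2-methyl-oxazaborolidine, catecholborane, toluene, −40 °C) should then deliver hydride to the face set by the large quaternary C2 against the small C4 methylene, giving 8 with the R configuration.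

Step 5. Exchange at the electron-rich, ortho-substituted benzoate may be sluggish, or the aluminium thiolate may cleave the aryl methyl ether. The fallback sets out from 8 and returns at 9. Saponification (LiOH, THF/H2O, 40 °C) gives (3R)-3-hydroxy-5-methoxy-2,2-dimethylchromane-8-carboxylic acid F7. Carbodiimide thioesterification (PhSH, DCC, cat. DMAP, CH2Cl2, 0 °C) then gives 9, the hindered C3 alcohol being far less nucleophilic than the thiol.

**Further compounds**

F1 | step 7 | (3R)-3-hydroxy-N,5-dimethoxy-N,2,2-trimethylchromane-8-carboxamide | COc1ccc(C(=O)N(C)OC)c2c1C[C@@H](O)C(C)(C)O2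
F2 | step 7 | tert-butyl(4-ethynylphenoxy)dimethylsilane | C#Cc1ccc(O[Si](C)(C)C(C)(C)C)cc1
F3 | step 7 | tert-butyl{4-[(E)-2-iodovinyl]phenoxy}dimethylsilane | I/C=C/c1ccc(O[Si](C)(C)C(C)(C)C)cc1
F4 | step 7 | (E)-2-[4-(tert-butyldimethylsilyloxy)phenyl]vinyllithium | [Li]/C=C/c1ccc(O[Si](C)(C)C(C)(C)C)cc1
F5 | step 7 | (E)-3-[4-(tert-butyldimethylsilyloxy)phenyl]-1-[(3R)-3-hydroxy-5-methoxy-2,2-dimethylchroman-8-yl]prop-2-en-1-one | COc1ccc(C(=O)/C=C/c2ccc(O[Si](C)(C)C(C)(C)C)cc2)c2c1C[C@@H](O)C(C)(C)O2
F6 | step 4 | methyl 5-methoxy-2,2-dimethyl-3-oxochromane-8-carboxylate | COc1ccc(C(=O)OC)c2c1CC(=O)C(C)(C)O2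
F7 | step 5 | (3R)-3-hydroxy-5-methoxy-2,2-dimethylchromane-8-carboxylic acid | COc1ccc(C(=O)O)c2c1C[C@@H](O)C(C)(C)O2
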